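**Plan**

Numbering: ring A = C1 (C=CH2), C2, C3 (OH), C4 (Br), C5 (CMe2), C6 (spiro). Ring B = C6, C7, C8, C9 (CH3, OH), C10 (Cl), C11.
Enabling feature: the C1 methylidene of ring A lies between spiro C6 and the C2 methylene. It can therefore be unmasked by protonating C2 of a ring-A allylsilane (C1=C2, CH2SiMe3 on C1), and that C1=C2 bond is an olefin-metathesis bond.
Cuts, in order: C–Si/C2–H (protodesilylation), C1=C2 (RCM), C2–C3 (vinyl addition), C4–Br, the two C1–CH2 bonds (silylmethyl addition to a lactone), C9–CH3, C10–Cl, C5–C6 ([3,3] shift).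
Forward: ring B is bought as a cyclohexanone ketal and an Ireland–Claisen shift joins C5 to C6. A temporary spiro δ-lactone (C1, O, C3–C6) holds both side arms while ring B is functionalised, then opens to the allylsilane. The chain grows to C2 and ring A closes last.
Stereochemistry: C6 comes from desymmetrising deprotonation with a chiral lithium amide, C10 from equilibration to the equatorial chloride, and C9 from equatorial methyl delivery. C4 comes from enamine catalysis and C3 from Cornforth/Felkin–Anh addition.

Key step: step 12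

Assumption 1: the sense of step 4 is taken from 4-tert-butylcyclohexanone, where the (R,R)-amide leads to the (S)-enol silane, the same spatial sense as 11. If the spiro lactone responds the other way, the (S,S)-amine is used.
Assumption 2: locants in all names follow the target numbering above, also where IUPAC rules would number a ring in the other direction. The bromine donor of step 9 is a known reagent made in one operation from 2,6-di-tert-butylphenol and bromine.

Step 1
Reactants: 1 1,4-dioxaspiro[4.5]decane-8-carboxylic acid; 2 prenyl bromide (1-bromo-3-methylbut-2-ene)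
Product: 3 prenyl 1,4-dioxaspiro[4.5]decane-8-carboxylate
Conditions: K2CO3, DMF, rt
Reagents that add atoms: prenyl bromide (2), CC(C)=CCBr
Why: SN2 O-alkylation of the potassium carboxylate by a primary allylic bromide is a standard acid-free esterification, so the dioxolane survives and no stereocentre is involved.

Step 2
Reactants: 3 prenyl 1,4-dioxaspiro[4.5]decane-8-carboxylate
Product: 6 8-(2-methylbut-3-en-2-yl)-1,4-dioxaspiro[4.5]decane-8-carboxylic acid, via silyl ketene acetal 4 (not isolated), via trimethylsilyl ester 5 (not isolated)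
Conditions: LDA, THF, −78 °C; TMSCl, −78 → 65 °C; aqueous work-up at pH 4–5
Reagents that add atoms: chlorotrimethylsilane, C[Si](C)(C)Cl (its silicon stays only in 4 and 5)
Why: Ireland–Claisen rearrangement: O-silylation of the ester enolate gives a fully substituted ketene acetal whose [3,3] shift through the dimethyl-substituted allyl terminus forms the C5–C6 bond between two quaternary carbons, a task for which this rearrangement is well established, and 6 keeps a mirror plane so no stereocentre arises.

Step 3
Reactants: 6 8-(2-methylbut-3-en-2-yl)-1,4-dioxaspiro[4.5]decane-8-carboxylic acid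
Product: 9 5,5-dimethyl-2-oxaspiro[5.5]undecane-1,9-dione, via bis(9-BBN) adduct 7 (not isolated), via hydroxy acid ketal 8 (not isolated)
Conditions: 9-BBN (2.5 equiv), THF, 0 → 50 °C; NaOH, H2O2, 0 °C; then 3 M HCl, THF, 40 °C
Reagents that add atoms: 9-BBN, B1C2CCCC1CCC2 (boron stays only in 7); hydrogen peroxide, OO; water, O
Why: Hydroboration–oxidation followed by acid lactonisation and ketal hydrolysis: one equivalent of 9-BBN is bound by the acid as an acyloxyborane that is not reduced further, the second puts boron on the terminal carbon (C3) of the neopentyl vinyl group, and after oxidation the δ-hydroxy acid closes under acid (gem-dialkyl effect) while the dioxolane is hydrolysed, giving an achiral keto lactone with no α-hydrogen on the lactone side.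

Step 4
Reactants: 9 5,5-dimethyl-2-oxaspiro[5.5]undecane-1,9-dione
Product: 11 (6R)-5,5-dimethyl-9-(trimethylsilyloxy)-2-oxaspiro[5.5]undec-9-en-1-one, via lithium enolate 10 (not isolated)
Conditions: (R,R)-bis(1-phenylethyl)amine hydrochloride, n-BuLi (2 equiv), THF; TMSCl (internal quench), then 9, −100 → −78 °C
Reagents that add atoms: chlorotrimethylsilane, C[Si](C)(C)Cl
Why: Enantioselective deprotonation by a C2-symmetric chiral lithium amide with in situ silylation is a known desymmetrisation of 4-substituted and 4,4-disubstituted cyclohexanones: with the quaternary C5 locked equatorial the base chooses between the enantiotopic axial hydrogens on C8 and C10, removal of the C10 hydrogen makes C6 a stereocentre (R here), and the hindered amide does not touch the non-enolisable lactone.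

Step 5
Reactants: 11 (6R)-5,5-dimethyl-9-(trimethylsilyloxy)-2-oxaspiro[5.5]undec-9-en-1-one
Product: 13 (6R,10S)-10-chloro-5,5-dimethyl-2-oxaspiro[5.5]undecane-1,9-dione, via axial 10-epi-chloride 12 (not isolated)
Conditions: NCS, THF, −78 → 0 °C; solvent change, LiCl, DMF, rt
Reagents that add atoms: N-chlorosuccinimide, O=C1CCC(=O)N1Cl
Why: Electrophilic α-chlorination of a silyl enol ether places chlorine on C10 only, and chloride exchange and enolisation in polar DMF should convert the axial epimer, which is syn-axial to the C1 carbonyl, into the equatorial (10S) chloride lying cis to C5.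

Step 6
Reactants: 13 (6R,10S)-10-chloro-5,5-dimethyl-2-oxaspiro[5.5]undecane-1,9-dione; 14 methyllithium
Product: 15 (6R,9R,10S)-10-chloro-9-hydroxy-5,5,9-trimethyl-2-oxaspiro[5.5]undecan-1-one
Conditions: ClTi(OiPr)3, MeLi, Et2O, −40 → 0 °C; then 13, CH2Cl2/Et2O, −30 °C → rt; aqueous NH4F work-up
Reagents that add atoms: methyllithium (14), [Li]C, delivered as methyltriisopropoxytitanium, C[Ti](OC(C)C)(OC(C)C)OC(C)C
Why: Carbonyl addition of a bulky, non-basic organotitanium reagent takes the ketone and leaves the hindered lactone, does not enolise the chloroketone, and should enter from the equatorial side of the locked chair (away from the axial hydrogens on C7 and C11), so that CH3 ends equatorial and trans to Cl and the OH axial and cis to Cl (9R), the usual outcome of methyl addition to 2-chlorocyclohexanones.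

Step 7
Reactants: 15 (6R,9R,10S)-10-chloro-9-hydroxy-5,5,9-trimethyl-2-oxaspiro[5.5]undecan-1-one; 16 (trimethylsilyl)methylmagnesium chloride
Product: 18 (1R,2S,4R)-2-chloro-4-(4-hydroxy-2-methylbutan-2-yl)-1-methyl-4-[3-(trimethylsilyl)prop-1-en-2-yl]cyclohexan-1-ol, via bis(silylmethyl)carbinol 17 (not isolated)
Conditions: anhydrous CeCl3, 16 (6 equiv), THF, −78 °C → rt; aq NH4Cl; crude 17, SiO2, CH2Cl2, rt
Reagents that add atoms: (trimethylsilyl)methylmagnesium chloride (16), C[Si](C)(C)C[Mg]Cl
Why: Cerium(III)-mediated double addition of the silylmethyl Grignard reagent to a lactone followed by Peterson elimination of one β-hydroxysilane arm is the known one-flask route from esters and lactones to 2-substituted allylsilanes; ring opening sets the C3 alcohol free without any protecting group, and one extra equivalent only deprotonates C9–OH, whose cis chloride cannot close to an epoxide.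

Step 8
Reactants: 18 (1R,2S,4R)-2-chloro-4-(4-hydroxy-2-methylbutan-2-yl)-1-methyl-4-[3-(trimethylsilyl)prop-1-en-2-yl]cyclohexan-1-ol
Product: 19 3-[(1R,3S,4R)-3-chloro-4-hydroxy-4-methyl-1-(3-trimethylsilylprop-1-en-2-yl)cyclohexyl]-3-methylbutanal
Conditions: TPAP (5 mol %), NMO, 4 Å MS, CH2Cl2, rt
Reagents that add atoms: none
Why: Ley–Griffith oxidation converts the only oxidisable (primary) alcohol into the aldehyde under neutral conditions, which avoids acid-triggered attack of the allylsilane on the new carbonyl group.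

Step 9
Reactants: 19 3-[(1R,3S,4R)-3-chloro-4-hydroxy-4-methyl-1-(3-trimethylsilylprop-1-en-2-yl)cyclohexyl]-3-methylbutanal
Product: 20 (2S)-2-bromo-3-[(1S,3S,4R)-3-chloro-4-hydroxy-4-methyl-1-(3-trimethylsilylprop-1-en-2-yl)cyclohexyl]-3-methylbutanal
Conditions: (S)-α,α-bis[3,5-bis(trifluoromethyl)phenyl]prolinol TMS ether (20 mol %), PhCO2H (cat.), H2O (cat.), 4,4-dibromo-2,6-di-tert-butylcyclohexa-2,5-dienone, CH2Cl2/pentane, −40 °C; cold filtration through silica, used at once
Reagents that add atoms: 4,4-dibromo-2,6-di-tert-butylcyclohexa-2,5-dien-1-one, CC(C)(C)C1=CC(Br)(Br)C=C(C(C)(C)C)C1=O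
Why: Enamine-catalysed asymmetric α-bromination of aldehydes, known for tert-alkyl-substituted acetaldehydes, brominates the E-enamine on the face left open by the diaryl(silyloxy)methyl group of the (S)-catalyst and so sets C4 as S independently of the remote ring centres, while the enamine outruns the far less nucleophilic allylsilane for this mild bromine donor.

Step 10
Reactants: 20 (2S)-2-bromo-3-[(1S,3S,4R)-3-chloro-4-hydroxy-4-methyl-1-(3-trimethylsilylprop-1-en-2-yl)cyclohexyl]-3-methylbutanal; 21 vinylmagnesium bromide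
Product: 22 (1R,2S,4S)-4-[(3S,4R)-3-bromo-4-hydroxy-2-methylhex-5-en-2-yl]-2-chloro-1-methyl-4-[3-(trimethylsilyl)prop-1-en-2-yl]cyclohexan-1-ol
Conditions: 21 (3.2 equiv), THF, −78 °C; AcOH/THF quench at −78 °C
Reagents that add atoms: vinylmagnesium bromide (21), C=C[Mg]Br
Why: Grignard addition to an α-haloaldehyde under Cornforth/polar Felkin–Anh control: with C–Br opposed to C=O the nucleophile passes H rather than the tert-alkyl C5 and should give the 3,4-anti bromohydrin (3R), which is the cis relation in ring A, while the cold quench forestalls epoxide closure and one equivalent is spent on C9–OH.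

Step 11
Reactants: 22 (1R,2S,4S)-4-[(3S,4R)-3-bromo-4-hydroxy-2-methylhex-5-en-2-yl]-2-chloro-1-methyl-4-[3-(trimethylsilyl)prop-1-en-2-yl]cyclohexan-1-ol
Product: 23 (1R,2S,4S)-4-[(3S,4R)-3-bromo-4-(tert-butyldimethylsilyloxy)-2-methylhex-5-en-2-yl]-2-chloro-1-methyl-4-[3-(trimethylsilyl)prop-1-en-2-yl]cyclohexan-1-ol
Conditions: TBSOTf (1.2 equiv), 2,6-lutidine, CH2Cl2, −78 → −20 °C
Reagents that add atoms: tert-butyldimethylsilyl triflate, CC(C)(C)[Si](C)(C)OS(=O)(=O)C(F)(F)F
Why: Silyl triflate/lutidine silylation should take the secondary allylic C3–OH ahead of the axial tertiary C9–OH flanked by C–Cl, and TBS is chosen because it outlasts the acid of step 13.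

Step 12
Reactants: 23 (1R,2S,4S)-4-[(3S,4R)-3-bromo-4-(tert-butyldimethylsilyloxy)-2-methylhex-5-en-2-yl]-2-chloro-1-methyl-4-[3-(trimethylsilyl)prop-1-en-2-yl]cyclohexan-1-ol
Product: 24 (3R,4S,6S,9R,10S)-4-bromo-3-(tert-butyldimethylsilyloxy)-10-chloro-5,5,9-trimethyl-1-(trimethylsilylmethyl)spiro[5.5]undec-1-en-9-ol
Conditions: Hoveyda–Grubbs II catalyst with N,N′-di-o-tolyl NHC (10 mol %), 1,4-benzoquinone (10 mol %), toluene (2 mM), 80 °C, Ar sparge
Reagents that add atoms: none
Why: The ruthenium alkylidene first exchanges onto the monosubstituted C2 vinyl group, the Ru=C2 carbene then adds across the 1,1-disubstituted C1 alkene by [2+2] cycloaddition, and cycloreversion of the metallacyclobutane delivers the C1=C2 double bond while the two terminal CH2 groups leave as ethene. The closest known reaction type is ring-closing metathesis of dienes carrying a 2-(silylmethyl)allyl unit to give cyclic allylsilanes with a trisubstituted ring alkene. Ring A (C1–C6) closes as a six-membered carbocycle, helped by the C5 gem-dimethyl group and quaternary C6, which press the two alkenes together (Thorpe–Ingold effect). No stereocentre is formed, and C3, C4, C6, C9 and C10 are not reacting atoms. The step needs chemoselectivity for the two terminal alkenes beside C–Br, C–Cl, a free tertiary OH and the allylic C–Si bond, all of which ruthenium carbenes tolerate, and it needs cyclisation to beat dimerisation, which high dilution, ethene removal and the small o-tolyl carbene ligand made for crowded alkenes should secure. Benzoquinone suppresses ruthenium hydrides that could isomerise the allyl silyl ether or the allylsilane.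

Step 13
Reactants: 24 (3R,4S,6S,9R,10S)-4-bromo-3-(tert-butyldimethylsilyloxy)-10-chloro-5,5,9-trimethyl-1-(trimethylsilylmethyl)spiro[5.5]undec-1-en-9-ol
Product: 25 (3R,4S,6S,9R,10S)-4-bromo-3-(tert-butyldimethylsilyloxy)-10-chloro-5,5,9-trimethyl-1-methylidenespiro[5.5]undecan-9-ol
Conditions: CF3CO2H (5 equiv), CH2Cl2, −40 → 0 °C; cold aq NaHCO3 quench
Reagents that add atoms: none
Why: Protodesilylation of an allylsilane (SE2′): the proton goes to C2 because the charge then sits on C1, tertiary and β to silicon, and loss of silicon leaves the exocyclic alkene regiospecifically; ionisation of C3–O is held back by the weakly basic, hindered silyl ether oxygen and the electron-withdrawing C4–Br, and the low temperature keeps the much less nucleophilic product alkene and the β-chloro tertiary alcohol untouched.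

Step 14
Reactants: 25 (3R,4S,6S,9R,10S)-4-bromo-3-(tert-butyldimethylsilyloxy)-10-chloro-5,5,9-trimethyl-1-methylidenespiro[5.5]undecan-9-ol
Product: 26 (3R,4S,6S,9R,10S)-4-bromo-10-chloro-5,5,9-trimethyl-1-methylidenespiro[5.5]undecane-3,9-diol (target)
Conditions: HF·pyridine, pyridine/THF, 0 °C → rt
Reagents that add atoms: none
Why: Fluoride-driven Si–O cleavage under weakly acidic buffered conditions removes the TBS group without base, so both cis halohydrins and the exocyclic alkene should remain as they are.

**Compound list**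

1 | 1,4-dioxaspiro[4.5]decane-8-carboxylic acid | O=C(O)C1CCC2(CC1)OCCO2 | starting material
2 | prenyl bromide (1-bromo-3-methylbut-2-ene) | CC(C)=CCBr | starting material
3 | prenyl 1,4-dioxaspiro[4.5]decane-8-carboxylate | CC(C)=CCOC(=O)C1CCC2(CC1)OCCO2 | intermediate
4 | prenyl trimethylsilyl ketene acetal of 3 | CC(C)=CCOC(O[Si](C)(C)C)=C1CCC2(CC1)OCCO2 | intermediate
5 | trimethylsilyl 8-(2-methylbut-3-en-2-yl)-1,4-dioxaspiro[4.5]decane-8-carboxylate | C=CC(C)(C)C1(C(=O)O[Si](C)(C)C)CCC2(CC1)OCCO2 | intermediate
6 | 8-(2-methylbut-3-en-2-yl)-1,4-dioxaspiro[4.5]decane-8-carboxylic acid | C=CC(C)(C)C1(C(=O)O)CCC2(CC1)OCCO2 | intermediate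
7 | bis(9-BBN) adduct of 6 (acyloxyborane at C1, primary alkylborane at C3) | O=C(OB1C2CCCC1CCC2)C1(C(C)(C)CCB2C3CCCC2CCC3)CCC2(CC1)OCCO2 | intermediate
8 | 8-(4-hydroxy-2-methylbutan-2-yl)-1,4-dioxaspiro[4.5]decane-8-carboxylic acid | OCCC(C)(C)C1(C(=O)O)CCC2(CC1)OCCO2 | intermediate
9 | 5,5-dimethyl-2-oxaspiro[5.5]undecane-1,9-dione | O=C1OCCC(C)(C)C12CCC(=O)CC2 | intermediate
10 | lithium (6R)-C9=C10 enolate of 9 | O=C1OCCC(C)(C)[C@]12CCC(O[Li])=CC2 | intermediate
11 | (6R)-5,5-dimethyl-9-(trimethylsilyloxy)-2-oxaspiro[5.5]undec-9-en-1-one | O=C1OCCC(C)(C)[C@]12CCC(O[Si](C)(C)C)=CC2 | intermediate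
12 | (6R,10R)-10-chloro-5,5-dimethyl-2-oxaspiro[5.5]undecane-1,9-dione (axial chloride) | O=C1OCCC(C)(C)[C@]12CCC(=O)[C@H](Cl)C2 | intermediate
13 | (6R,10S)-10-chloro-5,5-dimethyl-2-oxaspiro[5.5]undecane-1,9-dione (equatorial chloride) | O=C1OCCC(C)(C)[C@]12CCC(=O)[C@@H](Cl)C2 | intermediate
14 | methyllithium | [Li]C | starting material
15 | (6R,9R,10S)-10-chloro-9-hydroxy-5,5,9-trimethyl-2-oxaspiro[5.5]undecan-1-one | O=C1OCCC(C)(C)[C@]12CC[C@@](C)(O)[C@@H](Cl)C2 | intermediate
16 | (trimethylsilyl)methylmagnesium chloride | C[Si](C)(C)C[Mg]Cl | starting material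
17 | (1R,2S,4R)-2-chloro-4-(4-hydroxy-2-methylbutan-2-yl)-4-[2-hydroxy-1,3-bis(trimethylsilyl)propan-2-yl]-1-methylcyclohexan-1-ol | OCCC(C)(C)[C@@]1(C(O)(C[Si](C)(C)C)C[Si](C)(C)C)CC[C@@](C)(O)[C@@H](Cl)C1 | intermediate
18 | (1R,2S,4R)-2-chloro-4-(4-hydroxy-2-methylbutan-2-yl)-1-methyl-4-[3-(trimethylsilyl)prop-1-en-2-yl]cyclohexan-1-ol | OCCC(C)(C)[C@@]1(C(=C)C[Si](C)(C)C)CC[C@@](C)(O)[C@@H](Cl)C1 | intermediate
19 | 3-[(1R,3S,4R)-3-chloro-4-hydroxy-4-methyl-1-(3-trimethylsilylprop-1-en-2-yl)cyclohexyl]-3-methylbutanal | O=CCC(C)(C)[C@@]1(C(=C)C[Si](C)(C)C)CC[C@@](C)(O)[C@@H](Cl)C1 | intermediate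
20 | (2S)-2-bromo-3-[(1S,3S,4R)-3-chloro-4-hydroxy-4-methyl-1-(3-trimethylsilylprop-1-en-2-yl)cyclohexyl]-3-methylbutanal | O=C[C@@H](Br)C(C)(C)[C@@]1(C(=C)C[Si](C)(C)C)CC[C@@](C)(O)[C@@H](Cl)C1 | intermediate
21 | vinylmagnesium bromide | C=C[Mg]Br | starting material
22 | (1R,2S,4S)-4-[(3S,4R)-3-bromo-4-hydroxy-2-methylhex-5-en-2-yl]-2-chloro-1-methyl-4-[3-(trimethylsilyl)prop-1-en-2-yl]cyclohexan-1-ol | C=C[C@@H](O)[C@@H](Br)C(C)(C)[C@@]1(C(=C)C[Si](C)(C)C)CC[C@@](C)(O)[C@@H](Cl)C1 | intermediate
23 | C3-O-TBS ether of 22 (metathesis precursor) | C=C[C@@H](O[Si](C)(C)C(C)(C)C)[C@@H](Br)C(C)(C)[C@@]1(C(=C)C[Si](C)(C)C)CC[C@@](C)(O)[C@@H](Cl)C1 | intermediate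
24 | (3R,4S,6S,9R,10S)-4-bromo-3-(tert-butyldimethylsilyloxy)-10-chloro-5,5,9-trimethyl-1-(trimethylsilylmethyl)spiro[5.5]undec-1-en-9-ol | C[Si](C)(C)CC1=C[C@@H](O[Si](C)(C)C(C)(C)C)[C@@H](Br)C(C)(C)[C@]12CC[C@@](C)(O)[C@@H](Cl)C2 | intermediate
25 | (3R,4S,6S,9R,10S)-4-bromo-3-(tert-butyldimethylsilyloxy)-10-chloro-5,5,9-trimethyl-1-methylidenespiro[5.5]undecan-9-ol | C=C1C[C@@H](O[Si](C)(C)C(C)(C)C)[C@@H](Br)C(C)(C)[C@]12CC[C@@](C)(O)[C@@H](Cl)C2 | intermediate
26 | (3R,4S,6S,9R,10S)-4-bromo-10-chloro-5,5,9-trimethyl-1-methylidenespiro[5.5]undecane-3,9-diol | C=C1C[C@@H](O)[C@@H](Br)C(C)(C)[C@]12CC[C@@](C)(O)[C@@H](Cl)C2 | target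

Total step count: 14. Longest linear sequence: 14 steps (from 1).

**Steps most likely to fail**

**Step 12 (ring closure).** The Ru=C2 carbene may fail to engage the C1 alkene, which is crowded by quaternary C6 and the silylmethyl group. Dimerisation through the vinyl group, or catalyst decay with alkene isomerisation, would then take over.

- Fallback: close ring A at C2–C3 instead. Bromoaldehyde 20 already carries the allylsilane within reach of its carbonyl carbon.
- BF3·OEt2 (excess, because C9–OH binds one equivalent) in CH2Cl2 at −78 °C should trigger an intramolecular Hosomi–Sakurai reaction. The alkene CH2 becomes C2, silicon leaves, and the former silylmethyl carbon becomes the methylidene.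
- A chair transition state with Br equatorial and anti to the incoming carbon (polar Felkin–Anh) places the oxygen axial, that is cis to Br.
- This detour sets out from 20 and returns at 26. It makes no compound outside the list (F0).

**Step 13 (protodesilylation).** Acid may ionise the C3–O bond with simultaneous loss of silicon (vinylogous Peterson 1,4-elimination). Prolonged acid may also move the new alkene into the ring.

- Fallback: take the leaving group away by raising C3 to the ketone level, setting out from 24.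
- Buffered TBAF/AcOH (THF, 0 °C) cleaves only the O–Si bond to give the allylic alcohol (3R,4S,6S,9R,10S)-4-bromo-10-chloro-5,5,9-trimethyl-1-(trimethylsilylmethyl)spiro[5.5]undec-1-ene-3,9-diol F1.
- Dess–Martin periodinane gives the γ-silyl enone F2.
- TBAF/AcOH at −78 °C releases the dienolate, whose kinetic α-protonation at C2 gives the β,γ-unsaturated α′-bromoketone F3, which is used at once.
- DIBAL at −78 °C, approaching from the equatorial side because the axial C5 methyl blocks the other face, should give the axial alcohol cis to Br. The detour returns at 26.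

**Step 7 (allylsilane from the lactone).** The second silylmethyl addition may stall at the α-silyl ketone, because C1 lies beside two adjacent quaternary carbons. Desilylation to a methyl ketone would follow on work-up.

- Fallback: build the allylsilane by cross-coupling, setting out from 15.
- MeLi (3 equiv, THF, −78 °C) opens the lactone to the hydroxy methyl ketone F4.
- TESOTf/2,6-lutidine gives the bis(triethylsilyl) ether F5.
- KHMDS and the Comins reagent, acting at the only enolisable position, give the enol triflate F6.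
- Pd(PPh3)4-catalysed Kumada coupling with 16 gives the bis(triethylsilyl) allylsilane F7.
- Buffered TBAF/AcOH removes both TES groups, and the detour returns at 18.

**Further compounds**

F0 | step 12 | none | none
F1 | step 13 | (3R,4S,6S,9R,10S)-4-bromo-10-chloro-5,5,9-trimethyl-1-(trimethylsilylmethyl)spiro[5.5]undec-1-ene-3,9-diol | C[Si](C)(C)CC1=C[C@@H](O)[C@@H](Br)C(C)(C)[C@]12CC[C@@](C)(O)[C@@H](Cl)C2
F2 | step 13 | (4S,6S,9R,10S)-4-bromo-10-chloro-9-hydroxy-5,5,9-trimethyl-1-(trimethylsilylmethyl)spiro[5.5]undec-1-en-3-one | C[Si](C)(C)CC1=CC(=O)[C@@H](Br)C(C)(C)[C@]12CC[C@@](C)(O)[C@@H](Cl)C2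
F3 | step 13 | (4S,6S,9R,10S)-4-bromo-10-chloro-9-hydroxy-5,5,9-trimethyl-1-methylidenespiro[5.5]undecan-3-one | C=C1CC(=O)[C@@H](Br)C(C)(C)[C@]12CC[C@@](C)(O)[C@@H](Cl)C2
F4 | step 7 | 1-[(1R,3S,4R)-3-chloro-4-hydroxy-1-(4-hydroxy-2-methylbutan-2-yl)-4-methylcyclohexyl]ethan-1-one | OCCC(C)(C)[C@@]1(C(C)=O)CC[C@@](C)(O)[C@@H](Cl)C1
F5 | step 7 | bis(triethylsilyl) ether of F4 | CC[Si](CC)(CC)OCCC(C)(C)[C@@]1(C(C)=O)CC[C@@](C)(O[Si](CC)(CC)CC)[C@@H](Cl)C1
F6 | step 7 | enol triflate of F5 (CH2=C(OTf) on C6) | CC[Si](CC)(CC)OCCC(C)(C)[C@@]1(C(=C)OS(=O)(=O)C(F)(F)F)CC[C@@](C)(O[Si](CC)(CC)CC)[C@@H](Cl)C1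
F7 | step 7 | bis(triethylsilyl) ether of 18 | CC[Si](CC)(CC)OCCC(C)(C)[C@@]1(C(=C)C[Si](C)(C)C)CC[C@@](C)(O[Si](CC)(CC)CC)[C@@H](Cl)C1
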